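**Assumptions**
- Magnone B is drawn as the open hydroxy-ketone. I assume the cis-fused hemiketal tautomer formed in the last step opens to this form on work-up or silica.
- I assume the (S)-diarylprolinol catalyst gives the (2R,3S)-cyclopropane 4 by analogy with its known Michael selectivity. If the opposite sense is found, the (R)-catalyst is used.
- Target configuration from the SMILES: oxolane C5 (aryl) S, C4 (CH2OH) R, C3 (aroyl) R. The aryl group is trans to both neighbouring substituents, and CH2OH and aroyl are cis.

**Retrosynthesis**
1. Magnone B (10) comes from aryl-lithium addition to the cis-fused furo[3,4-c]furanone lactone 8. The lactone ring-opens to the CH2OH and aroyl groups, which are forced cis.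
2. Lactone 8 comes from decarboxylation of the ring-fusion ester in 7, and the cis ring fusion fixes C4 (oxolane C3).
3. Compound 7 comes from a proposed new [3+2] annulation of the cyclopropane-fused lactone 5 (a donor–acceptor cyclopropane) with formaldehyde from trioxane. This forms the THF ring (C2–O and C4–C5 bonds), gives the 2,3-trans aryl, and makes the bicycle cis-fused.
4. Compound 5 comes from reduction and lactonisation of the formyl cyclopropane 4, which comes from organocatalytic enantioselective cyclopropanation of enal 1 with bromomalonate 2 (this sets C3).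
5. Rings are formed in the order cyclopropane, γ-lactone, THF.

**Step 1**
Reactants: 1 (E)-3,4,5-trimethoxycinnamaldehyde; 2 dimethyl bromomalonate; 3 (S)-diphenylprolinol TMS ether (catalyst)
Product: 4 dimethyl (2R,3S)-2-formyl-3-(3,4,5-trimethoxyphenyl)cyclopropane-1,1-dicarboxylate
Conditions: 3 (20 mol %), 2,6-lutidine (1.1 equiv), CH2Cl2, 25 °C, 24 h
Reagents that add atoms: none
Why: Iminium-activated Michael-initiated ring closure (Michael addition, then 3-exo-tet displacement of bromide by the enamine). The bulky silyl ether shields one iminium face, so the malonate adds to the β-carbon selectively, which sets the absolute configuration of the carbon that becomes C3, and the cyclopropane is trans.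

**Step 2**
Reactants: 4
Product: 5 methyl (1S,5R,6S)-2-oxo-6-(3,4,5-trimethoxyphenyl)-3-oxabicyclo[3.1.0]hexane-1-carboxylate
Conditions: NaBH4, MeOH/CH2Cl2, –20 °C, 20 min; then cat. DBU, PhMe, 25 °C, 2 h
Reagents that add atoms: none (NaBH4 delivers only H; MeOH is lost on lactonisation)
Why: Chemoselective aldehyde reduction, then 5-exo lactonisation of the CH2OH onto the ester cis to it on the gem-diester carbon (acyl substitution). This locks the CH2O/C=O cis relationship, and no stereocentre is touched.

**Step 3**
Reactants: 5; 6 1,3,5-trioxane
Product: 7 methyl (3aR,4S,6aR)-1-oxo-4-(3,4,5-trimethoxyphenyl)tetrahydro-1H,3H-furo[3,4-c]furan-6a-carboxylate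
Conditions: Sc(OTf)3 (20 mol %), 4 Å MS, 1,2-dichloroethane, 80 °C, sealed tube
Reagents that add atoms: none beyond reactant 6 (it supplies the CH2O unit)
Why: Proposed new method: Sc(III) chelates the lactone C=O and the ester C=O on the acceptor carbon and heterolyses the donor–acceptor C–C bond, with the trimethoxybenzylic cation as donor. Formaldehyde released from trioxane adds through oxygen at the benzylic carbon, and the chelated enolate then closes onto the oxocarbenium CH2 (5-exo). This is the closest known reaction, the Sn(II)/Sc(III) [3+2] annulation of donor–acceptor cyclopropanes with aldehydes. It is new here because the partner is formaldehyde (not yet shown for this reaction class) and the acceptor is a cyclopropane-fused lactone. The new ring must be cis-fused to the lactone. The benzylic C–O bond is reversible under Lewis acid, so the aryl ends up exo (2,3-trans). The quaternary ring-fusion carbon is erased in the next step.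

**Step 4**
Reactants: 7
Product: 8 (3aR,4S,6aR)-4-(3,4,5-trimethoxyphenyl)tetrahydro-1H,3H-furo[3,4-c]furan-1-one
Conditions: LiCl, H2O, DMSO, 150 °C
Reagents that add atoms: none (H2O adds only H)
Why: Krapcho dealkoxycarbonylation. The lactone enolate can only be protonated on the convex face, because a trans-fused 5,5-bicycle is impossible, so this sets C4 (oxolane C3) cis to the CH2O arm.

**Step 5**
Reactants: 8; 9 4-bromo-1,2-dimethoxybenzene (via its aryllithium)
Product: 10 Magnone B, [(3R,4R,5S)-4-(hydroxymethyl)-5-(3,4,5-trimethoxyphenyl)oxolan-3-yl](3,4-dimethoxyphenyl)methanone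
Conditions: 9 + n-BuLi, THF, –78 °C, 20 min; add 8, –78 °C, 30 min; quench with sat. NH4Cl at –78 °C
Reagents that add atoms: 3,4-dimethoxyphenyllithium, COc1ccc([Li])cc1OC (n-BuLi is not incorporated)
Why: Single addition of an aryl-lithium to a γ-lactone gives a stable lithium hemiketal alkoxide. Protonation releases the hydroxy ketone (ring–chain tautomer) and no stereocentre is altered. The cold quench avoids epimerisation α to the ketone.

**Compound list**
1 | (E)-3,4,5-trimethoxycinnamaldehyde | COc1cc(/C=C/C=O)cc(OC)c1OC | starting material
2 | dimethyl bromomalonate | COC(=O)C(Br)C(=O)OC | starting material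
3 | (S)-diphenylprolinol TMS ether | C[Si](C)(C)OC(c1ccccc1)(c1ccccc1)[C@@H]1CCCN1 | starting material (catalyst)
4 | dimethyl (2R,3S)-2-formyl-3-(3,4,5-trimethoxyphenyl)cyclopropane-1,1-dicarboxylate | COC(=O)C1(C(=O)OC)[C@H](C=O)[C@H]1c1cc(OC)c(OC)c(OC)c1 | intermediate
5 | methyl (1S,5R,6S)-2-oxo-6-(3,4,5-trimethoxyphenyl)-3-oxabicyclo[3.1.0]hexane-1-carboxylate | COC(=O)[C@@]12C(=O)OC[C@@H]1[C@H]2c1cc(OC)c(OC)c(OC)c1 | intermediate
6 | 1,3,5-trioxane | C1OCOCO1 | starting material
7 | methyl (3aR,4S,6aR)-1-oxo-4-(3,4,5-trimethoxyphenyl)tetrahydro-1H,3H-furo[3,4-c]furan-6a-carboxylate | O=C1OC[C@H]2[C@]1(C(=O)OC)CO[C@@H]2c1cc(OC)c(OC)c(OC)c1 | intermediate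
8 | (3aR,4S,6aR)-4-(3,4,5-trimethoxyphenyl)tetrahydro-1H,3H-furo[3,4-c]furan-1-one | O=C1OC[C@H]2[C@@H]1CO[C@@H]2c1cc(OC)c(OC)c(OC)c1 | intermediate
9 | 4-bromo-1,2-dimethoxybenzene | COc1ccc(Br)cc1OC | starting material
10 | Magnone B | COc1ccc(C(=O)[C@H]2CO[C@H](c3cc(OC)c(OC)c(OC)c3)[C@H]2CO)cc1OC | target

Formula check: 4 is C17H20O8, 5 is C16H18O7, 7 is C17H20O8, 8 is C15H18O6, and 10 is C23H28O8 (8 plus veratrole's aryl and H).

**Totals**
- Total steps: 5. Longest linear sequence: 5, from compound 1.

**Three steps most likely to fail**
1. **Step 3 (proposed new [3+2] with formaldehyde).** Trioxane may not depolymerise cleanly, or the exo/endo selectivity at C2 may be poor.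
 - Fallback: run the known Sn(OTf)2-catalysed [3+2] of 5 with ethyl glyoxylate. Then cleave the C5 ester and remove that carboxyl by Barton decarboxylation, after which Krapcho (Step 4) removes the ring-fusion ester.
2. **Step 4 (Krapcho).** The lactone enolate has a β-alkoxy leaving group, so E1cB ring-opening to an α-methylene lactone may compete.
 - Fallback: cleave the methyl ester with Me3SnOH, form the Barton PTOC ester, and decarboxylate with tBuSH/Bu3SnH. The intermediate radical is reduced from the convex face, with no enolate involved, so cis-fusion is retained.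
3. **Step 5 (aryl-lithium addition).** Over-addition to the diaryl carbinol, or α-deprotonation followed by β-elimination, may occur.
 - Fallback: open lactone 8 with MeNHOMe·HCl/AlMe3 to the hydroxy Weinreb amide, protect as the TBS ether, add ArMgBr (less basic), then remove TBS with HF·pyridine.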